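**Retrosynthetic overview**
1. The two sulfates go on last (hydroquinone + SO3·pyridine); the hydroquinone is carried as its dimethyl ether, the ring A carbonyl (C3) is removed by Wolff–Kishner reduction, and the C15 methyl stereocentre comes from a late MHAT hydrogenation.
2. Key step: the C4 quaternary centre and the trans ring fusion (C5) are set after fragment union by Birch-type reductive methylation of a C4-alkylated enone. The usual C13–C14 disconnection (decalin-ethyl organometallic + hindered oxepane ketone) is not used.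
3. Union: sp3–sp2 Suzuki coupling of a 9-BBN borane (from a C14 vinyl carbinol) with an α-iodoenone that already carries the C8=C9 alkene and the arylmethyl group.
4. Left half from (R)-Wieland–Miescher ketone (rings A and B preformed; enol triflate, benzylzinc Negishi). Right half from 2-methylcyclohexane-1,3-dione (carbocycle preformed; CBS desymmetrisation, then oxepane closure).
5. Ring order: cyclohexane (given) → oxepane closed; decalin (given) → its stereocentres C5 and C4 last, then C15.

Assumption: the target is taken as the free bis(hydrogen sulfate) as drawn; it is released from its pyridinium salt by cold cation exchange in the last step.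
Numbering used: decalin C1–C10 (C4 quaternary, C8=C9, C10 angular methyl), benzylic carbon C11, linker C12–C13, cyclohexane C14–C19, oxepane C20–C23 (ring oxygen between C18 and C23).

**Route**

Step 1
Reactants: 1 2-methylcyclohexane-1,3-dione; 2 acrolein
Product: 3 3-(1-methyl-2,6-dioxocyclohexyl)propanal
Conditions: H2O, rt, 12 h
Reagents that add atoms: none
Why: Michael addition of the enolised dione to acrolein in water is a known high-yielding conjugate addition and creates the future C19 quaternary carbon (still achiral).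

Step 2
Reactants: 3 3-(1-methyl-2,6-dioxocyclohexyl)propanal
Product: 4 2-methyl-2-(4-methylpent-3-en-1-yl)cyclohexane-1,3-dione
Conditions: i-PrPPh3I, n-BuLi, THF, 0 °C; then 3, −78 °C → rt
Reagents that add atoms: isopropyltriphenylphosphonium iodide, CC(C)[P+](c1ccccc1)(c1ccccc1)c1ccccc1.[I-]
Why: Wittig olefination with the non-stabilised isopropylidene ylide is much faster at the aldehyde than at the two neopentyl ketones at −78 °C and installs the C22=C23 alkene.

Step 3
Reactants: 4 2-methyl-2-(4-methylpent-3-en-1-yl)cyclohexane-1,3-dione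
Product: 5 (2S,3S)-3-hydroxy-2-methyl-2-(4-methylpent-3-en-1-yl)cyclohexan-1-one
Conditions: (R)-2-methyl-CBS-oxazaborolidine (20 mol%), catecholborane, toluene, −60 °C
Reagents that add atoms: none
Why: Corey–Bakshi–Shibata reduction desymmetrises the prochiral dione; the (R)-catalyst gives the (S)-carbinol (quaternary carbon as the large group) and hydride enters anti to the larger C2 chain, so the C18 hydroxyl ends cis to the chain and C19 becomes (S).

Step 4
Reactants: 5 (2S,3S)-3-hydroxy-2-methyl-2-(4-methylpent-3-en-1-yl)cyclohexan-1-one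
Product: 6 (5aS,9aS)-2,2,5a-trimethyloctahydro-1-benzoxepin-6(2H)-one
Conditions: Co[N,N'-bis(3,5-di-tert-butylsalicylidene)-1,2-cyclohexanediaminate] (3 mol%), N-fluoro-2,4,6-trimethylpyridinium triflate, PhSiH3, PhCF3, rt
Reagents that add atoms: none
Why: Cobalt-hydride MHAT with radical-polar crossover (Mukaiyama-type Markovnikov hydroalkoxylation) puts H on C22 and lets the C18 hydroxyl trap the tertiary C23 cation equivalent in a seven-membered closure; the cis ring fusion follows from the cis OH/chain relationship set in step 3.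

Step 5
Reactants: 6 (5aS,9aS)-2,2,5a-trimethyloctahydro-1-benzoxepin-6(2H)-one
Product: 7 (5aS,9aS)-2,2,5a,7-tetramethyloctahydro-1-benzoxepin-6(2H)-one (C15 epimer mixture)
Conditions: LiN(i-Pr)2, THF, −78 °C; MeI, −78 → 0 °C
Reagents that add atoms: iodomethane, [CH3]I
Why: The C14 ketone can enolise only toward C15, so enolate C-methylation is regiospecific; the C15 configuration does not matter because it is erased in step 6.

Step 6
Reactants: 7 (5aS,9aS)-2,2,5a,7-tetramethyloctahydro-1-benzoxepin-6(2H)-one
Product: 9 (5aS,9aS)-2,2,5a,7-tetramethyl-3,4,5,5a,9,9a-hexahydro-1-benzoxepin-6(2H)-one, via silyl enol ether 8 (not isolated)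
Conditions: LiN(i-Pr)2, Me3SiCl, THF, −78 °C; then Pd(OAc)2 (1.05 equiv), MeCN, rt
Reagents that add atoms: none
Why: Saegusa–Ito oxidation: the tetrasubstituted silyl enol ether gives a palladium enolate that undergoes β-hydride elimination into the ring, converging both C15 epimers on the conjugated C15=C16 enone.

Step 7
Reactants: 9 (5aS,9aS)-2,2,5a,7-tetramethyl-3,4,5,5a,9,9a-hexahydro-1-benzoxepin-6(2H)-one
Product: 10 (5aS,6R,9aS)-6-ethenyl-2,2,5a,7-tetramethyl-2,3,4,5,5a,6,9,9a-octahydro-1-benzoxepin-6-ol
Conditions: CH2=CHMgBr, CeCl3, THF, −78 °C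
Reagents that add atoms: vinylmagnesium bromide, C=C[Mg]Br
Why: Organocerium 1,2-addition (Imamoto) avoids enolisation and conjugate addition, and the small vinyl nucleophile attacks C14 on the convex face of the cis-fused bicycle (anti to the oxepane CH2 on C19 and to the ring oxygen), so vinyl ends cis to the C19 methyl and the hydroxyl cis to the ring oxygen.

Step 8
Reactants: 11 (R)-Wieland–Miescher ketone
Product: 12 (R)-Wieland–Miescher ketone C3 1,3-dithiolane (C9 ketone free)
Conditions: HSCH2CH2SH, TsOH (cat.), AcOH, rt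
Reagents that add atoms: ethane-1,2-dithiol, SCCS
Why: Acid-catalysed thioketalisation is selective for the conjugated carbonyl of this diketone (the opposite of diol ketalisation), masking the enone and leaving the neopentyl C9 ketone free.

Step 9
Reactants: 12 (R)-Wieland–Miescher ketone C3 1,3-dithiolane
Product: 13 C8-methyl C9 ketone dithiolane (C8 epimer mixture)
Conditions: LiN(i-Pr)2, THF, −78 °C; MeI, −78 → 0 °C
Reagents that add atoms: iodomethane, [CH3]I
Why: The C9 ketone has α-hydrogens only at C8 (C10 is quaternary), so kinetic enolate methylation is regiospecific and the C8 configuration is irrelevant because C8 becomes sp2 in step 10.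

Step 10
Reactants: 13 C8-methyl C9 ketone dithiolane
Product: 14 C8=C9 enol triflate dithiolane
Conditions: KN(SiMe3)2, THF, −78 °C; PhNTf2, −78 → 0 °C
Reagents that add atoms: N-phenylbis(trifluoromethanesulfonimide), O=S(=O)(N(c1ccccc1)S(=O)(=O)C(F)(F)F)C(F)(F)F
Why: Deprotonation of the C8 methine gives the only possible (tetrasubstituted) enolate, and O-sulfonylation fixes the C8=C9 double bond as an alkenyl triflate, as for 2,6,6-trimethylcyclohexenyl triflate.

Step 11
Reactants: 14 C8=C9 enol triflate dithiolane; 15 2,5-dimethoxybenzyl chloride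
Product: 17 C9-(2,5-dimethoxybenzyl) diene dithiolane, via benzylzinc chloride 16 (not isolated)
Conditions: 15, Zn dust, LiCl, THF, rt; then 14, Pd(OAc)2 (3 mol%), SPhos (6 mol%), THF, 50 °C
Reagents that add atoms: none
Why: Negishi coupling: the benzylic zinc reagent from LiCl-assisted zinc insertion couples with the hindered alkenyl triflate under Pd/biarylphosphine catalysis, forming the C9–C11 bond with the alkene locked at C8=C9.

Step 12
Reactants: 17 C9-(2,5-dimethoxybenzyl) diene dithiolane
Product: 18 (4aR)-5-(2,5-dimethoxybenzyl)-4a,6-dimethyl-4,4a,7,8-tetrahydronaphthalen-2(3H)-one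
Conditions: MeI, CaCO3, MeCN/H2O (4:1), 45 °C
Reagents that add atoms: water, O
Why: S-alkylative hydrolysis of the allylic dithiolane (sulfonium formation, then attack by water) regenerates the enone under near-neutral conditions that spare the electron-rich arene and the tetrasubstituted alkene.

Step 13
Reactants: 18 (4aR)-5-(2,5-dimethoxybenzyl)-4a,6-dimethyl-4,4a,7,8-tetrahydronaphthalen-2(3H)-one
Product: 19 α-iodoenone (18 with iodine on the enone α-carbon C4)
Conditions: I2, pyridine, DMAP (cat.), CH2Cl2, rt → 40 °C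
Reagents that add atoms: iodine, [I][I]
Why: Johnson-type α-iodination (amine conjugate addition, iodination of the resulting enolate, elimination) gives the 4-iodo enone, and I2/pyridine is too mild to iodinate the dimethoxyarene or add irreversibly to the hindered C8=C9 alkene.

Step 14
Reactants: 10 (5aS,6R,9aS)-6-ethenyl-2,2,5a,7-tetramethyl-2,3,4,5,5a,6,9,9a-octahydro-1-benzoxepin-6-ol; 19 α-iodoenone
Product: 21 coupled enone (C4 of the enone bonded to C12 of the CH2CH2 linker to C14), via alkylborane 20 (not isolated)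
Conditions: 10, 9-BBN, THF, rt; then 19, PdCl2(dppf) (5 mol%), AsPh3, Cs2CO3, DMF/H2O, rt
Reagents that add atoms: none
Why: 9-BBN hydroborates only the monosubstituted vinyl group (anti-Markovnikov, not the ring trisubstituted alkene), and the primary B-alkyl borane then undergoes B-alkyl Suzuki–Miyaura coupling with the α-iodoenone to form the C4–C12 bond.

Step 15
Reactants: 21 coupled enone
Product: 23 trans-fused C3 ketone with the C4 quaternary centre (C4 methyl trans and linker cis to the C10 methyl), via lithium enolate 22 (not isolated)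
Conditions: Li (2.2 equiv), NH3/THF, −78 °C; then MeI, −78 → −33 °C; aqueous work-up
Reagents that add atoms: iodomethane, [CH3]I
Why: Stork reductive alkylation (Birch-type enone reduction): axial protonation at C5 (the C14 hydroxyl is the internal proton source) gives the trans-fused C3–C4 lithium enolate regiospecifically, and MeI alkylates C4 on the face opposite the angular C10 methyl, which places the new methyl trans and the existing linker cis to it while isolated alkenes and the dimethoxyarene survive without an added proton donor.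

Step 16
Reactants: 23 trans-fused C3 ketone with the C4 quaternary centre
Product: 24 C15-saturated ketone (C15 methyl cis to the C14 hydroxyl)
Conditions: Mn(dpm)3 (dpm = 2,2,6,6-tetramethylheptane-3,5-dionate, 10 mol%), PhSiH3, t-BuOOH, i-PrOH, rt
Reagents that add atoms: none
Why: MHAT hydrogenation (Mukaiyama–Shenvi type): H adds to C16 and the tertiary C15 radical takes its second hydrogen axially, giving the thermodynamically favoured equatorial methyl (the epimer would be syn-axial to the C19 methyl), while the tetrasubstituted, neopentyl C8=C9 alkene is too hindered to accept a hydrogen atom.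

Step 17
Reactants: 24 C15-saturated ketone
Product: 26 C3-deoxygenated dimethyl ether, via hydrazone 25 (not isolated)
Conditions: N2H4·H2O, KOH, diethylene glycol, 130 → 210 °C
Reagents that add atoms: none
Why: Wolff–Kishner reduction (Huang-Minlon) removes the hindered C3 carbonyl as in 4,4-disubstituted 3-keto terpenoids, and the strongly basic medium tolerates the aryl ethers, the tertiary alcohol, the oxepane and the tetrasubstituted alkene.

Step 18
Reactants: 26 C3-deoxygenated dimethyl ether
Product: 28 hydroquinone, via quinone 27 (not isolated)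
Conditions: (NH4)2Ce(NO3)6, MeCN/H2O, 0 °C; then aq. Na2S2O4, Et2O, rt
Reagents that add atoms: water, O
Why: Oxidative demethylation of the 1,4-dimethoxyarene by the ceric salt (electron transfer, addition of water, loss of methanol) gives the benzoquinone, which dithionite reduces in the same operation to the hydroquinone.

Step 19
Reactants: 28 hydroquinone
Product: 30 CNP0125037.3, via pyridinium disulfate 29 (not isolated)
Conditions: SO3·pyridine (6 equiv), pyridine, 40 °C; then H+ exchange resin, MeOH/H2O, 0 °C
Reagents that add atoms: sulfur trioxide–pyridine complex, [O-]S(=O)(=O)[n+]1ccccc1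
Why: O-sulfonation of both phenols with the SO3–pyridine complex is fast, whereas the hindered axial tertiary C14 alcohol does not react, and cation exchange releases the bis(hydrogen sulfate).

**Compound list**
1 | 2-methylcyclohexane-1,3-dione | CC1C(=O)CCCC1=O | starting material
2 | acrolein | C=CC=O | starting material
3 | 3-(1-methyl-2,6-dioxocyclohexyl)propanal | O=CCCC1(C)C(=O)CCCC1=O | intermediate
4 | 2-methyl-2-(4-methylpent-3-en-1-yl)cyclohexane-1,3-dione | CC(C)=CCCC1(C)C(=O)CCCC1=O | intermediate
5 | (2S,3S)-3-hydroxy-2-methyl-2-(4-methylpent-3-en-1-yl)cyclohexan-1-one (OH cis to the alkenyl chain) | O=C1CCC[C@H](O)[C@]1(C)CCC=C(C)C | intermediate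
6 | (5aS,9aS)-2,2,5a-trimethyloctahydro-1-benzoxepin-6(2H)-one (cis-fused; 9a-H and 5a-CH3 on the same face) | O=C1CCC[C@@H]2OC(C)(C)CCC[C@@]21C | intermediate
7 | (5aS,9aS)-2,2,5a,7-tetramethyloctahydro-1-benzoxepin-6(2H)-one, C7 (= C15) epimer mixture | O=C1C(C)CC[C@@H]2OC(C)(C)CCC[C@@]21C | intermediate
8 | (5aS,9aS)-2,2,5a,7-tetramethyl-6-(trimethylsilyloxy)-2,3,4,5,5a,8,9,9a-octahydro-1-benzoxepine | C[Si](C)(C)OC1=C(C)CC[C@@H]2OC(C)(C)CCC[C@@]21C | intermediate
9 | (5aS,9aS)-2,2,5a,7-tetramethyl-3,4,5,5a,9,9a-hexahydro-1-benzoxepin-6(2H)-one | O=C1C(C)=CC[C@@H]2OC(C)(C)CCC[C@@]21C | intermediate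
10 | (5aS,6R,9aS)-6-ethenyl-2,2,5a,7-tetramethyl-2,3,4,5,5a,6,9,9a-octahydro-1-benzoxepin-6-ol (OH cis to the ring oxygen, vinyl cis to 5a-CH3) | C=C[C@@]1(O)C(C)=CC[C@@H]2OC(C)(C)CCC[C@@]21C | intermediate
11 | (R)-Wieland–Miescher ketone, (8aR)-8a-methyl-3,4,8,8a-tetrahydronaphthalene-1,6(2H,7H)-dione | O=C1[C@]2(C)CCC(=O)C=C2CCC1 | starting material
12 | 11 with the enone carbonyl (C3) as its 1,3-dithiolane; C9 ketone free; C10 as in 11 | O=C1[C@]2(C)CCC3(SCCS3)C=C2CCC1 | intermediate
13 | 12 methylated at C8 (α to the C9 ketone), C8 epimer mixture | O=C1[C@]2(C)CCC3(SCCS3)C=C2CCC1C | intermediate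
14 | C8=C9 enol triflate of 13 (C9–OTf, C8–CH3; C3 dithiolane; C4=C5 alkene) | CC1=C(OS(=O)(=O)C(F)(F)F)[C@]2(C)CCC3(SCCS3)C=C2CC1 | intermediate
15 | 2,5-dimethoxybenzyl chloride | COc1ccc(OC)c(CCl)c1 | starting material
16 | (2,5-dimethoxybenzyl)zinc chloride | COc1ccc(OC)c(C[Zn]Cl)c1 | intermediate
17 | 14 with the triflate replaced by the 2,5-dimethoxybenzyl group (C9–C11 bond) | CC1=C(Cc2cc(OC)ccc2OC)[C@]2(C)CCC3(SCCS3)C=C2CC1 | intermediate
18 | (4aR)-5-(2,5-dimethoxybenzyl)-4a,6-dimethyl-4,4a,7,8-tetrahydronaphthalen-2(3H)-one | CC1=C(Cc2cc(OC)ccc2OC)[C@]2(C)CCC(=O)C=C2CC1 | intermediate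
19 | 18 bearing iodine on the enone α-carbon (C4); C10 unchanged | CC1=C(Cc2cc(OC)ccc2OC)[C@]2(C)CCC(=O)C([I])=C2CC1 | intermediate
20 | B-alkyl-9-BBN from 10: 9-BBN boron on the terminal carbon (C12) of the former vinyl group; stereocentres as in 10 | C1CCC2CCCC1B2CC[C@@]1(O)C(C)=CC[C@@H]2OC(C)(C)CCC[C@@]21C | intermediate
21 | coupled enone: 18 with C4–H replaced by the CH2CH2 linker (C12–C13) to C14 of the benzoxepinol; stereocentres as in 10 and 18 | CC1=C(Cc2cc(OC)ccc2OC)[C@]2(C)CCC(=O)C(CC[C@@]3(O)C(C)=CC[C@@H]4OC(C)(C)CCC[C@@]43C)=C2CC1 | intermediate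
22 | dilithium species: C3–C4 lithium enolate with C5–H trans to C10–CH3, and C14 lithium alkoxide | CC1=C(Cc2cc(OC)ccc2OC)[C@]2(C)CCC(O[Li])=C(CC[C@@]3(O[Li])C(C)=CC[C@@H]4OC(C)(C)CCC[C@@]43C)[C@H]2CC1 | intermediate
23 | trans-decalin C3 ketone: C5–H trans to C10–CH3; C4 quaternary with new CH3 trans and linker cis to C10–CH3; C15=C16 alkene retained | CC1=C(Cc2cc(OC)ccc2OC)[C@]2(C)CCC(=O)[C@@](C)(CC[C@@]3(O)C(C)=CC[C@@H]4OC(C)(C)CCC[C@@]43C)[C@H]2CC1 | intermediate
24 | 23 with C15=C16 hydrogenated; C15–CH3 cis to C14–OH and trans to C19–CH3 | CC1=C(Cc2cc(OC)ccc2OC)[C@]2(C)CCC(=O)[C@@](C)(CC[C@@]3(O)[C@H](C)CC[C@@H]4OC(C)(C)CCC[C@@]43C)[C@H]2CC1 | intermediate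
25 | C3 hydrazone of 24 | CC1=C(Cc2cc(OC)ccc2OC)[C@]2(C)CCC(=NN)[C@@](C)(CC[C@@]3(O)[C@H](C)CC[C@@H]4OC(C)(C)CCC[C@@]43C)[C@H]2CC1 | intermediate
26 | 24 with C3 reduced to CH2 (hydroquinone dimethyl ether of the target skeleton) | CC1=C(Cc2cc(OC)ccc2OC)[C@]2(C)CCC[C@@](C)(CC[C@@]3(O)[C@H](C)CC[C@@H]4OC(C)(C)CCC[C@@]43C)[C@H]2CC1 | intermediate
27 | 2-substituted 1,4-benzoquinone corresponding to 26 | CC1=C(CC2=CC(=O)C=CC2=O)[C@]2(C)CCC[C@@](C)(CC[C@@]3(O)[C@H](C)CC[C@@H]4OC(C)(C)CCC[C@@]43C)[C@H]2CC1 | intermediate
28 | hydroquinone (target without the two sulfate groups) | CC1=C(Cc2cc(O)ccc2O)[C@]2(C)CCC[C@@](C)(CC[C@@]3(O)[C@H](C)CC[C@@H]4OC(C)(C)CCC[C@@]43C)[C@H]2CC1 | intermediate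
29 | bis(pyridinium) salt of the target disulfate | CC1=C(Cc2cc(OS(=O)(=O)[O-])ccc2OS(=O)(=O)[O-])[C@]2(C)CCC[C@@](C)(CC[C@@]3(O)[C@H](C)CC[C@@H]4OC(C)(C)CCC[C@@]43C)[C@H]2CC1.c1cc[nH+]cc1.c1cc[nH+]cc1 | intermediate
30 | CNP0125037.3, hydroquinone bis(hydrogen sulfate) | CC1=C(Cc2cc(OS(=O)(=O)O)ccc2OS(=O)(=O)O)[C@]2(C)CCC[C@@](C)(CC[C@@]3(O)[C@H](C)CC[C@@H]4OC(C)(C)CCC[C@@]43C)[C@H]2CC1 | target

**Totals and risks**
Total steps: 19. Longest linear sequence: 13 steps (steps 1–7, then 14–19); the branch from 11 is 12 steps (steps 8–13, then 14–19).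

The three steps most likely to fail:

Step 4 (seven-membered ether closure by hydroalkoxylation; elimination or alkene isomerisation may compete). The fallback sets out from 5 and returns at 6. Treat 5 with 2,4,4,6-tetrabromocyclohexa-2,5-dienone in MeNO2 at 0 °C: bromonium-induced Markovnikov etherification, the mode used for 3-bromo-2,2-dimethyloxepanes, gives the bromo-oxepane ketone F1. Radical debromination with Bu3SnH/AIBN in toluene at 80 °C then gives 6.

Step 13 (α-iodination of a β,β-disubstituted enone, where amine conjugate addition is hindered). The fallback sets out from 14 and returns at 21 by reversing the order of the two couplings. Unmask 14 with MeI/CaCO3 in aqueous MeCN to the enone triflate F2. Because no electron-rich arene is present yet, classical addition–elimination (Br2, CH2Cl2, 0 °C; then Et3N) can be used to make the α-bromoenone triflate F3. Couple F3 chemoselectively at the C–Br bond with borane 20 under the step 14 conditions to give the coupled enone triflate F4. Negishi coupling of F4 with zinc reagent 16 under the step 11 conditions then installs the arylmethyl group and gives 21.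

Step 15 (reductive methylation on the fully coupled substrate; simple protonation of the enolate in ammonia or poor C-alkylation are the likely failures). The fallback sets out from 21 and returns at 23 by separating reduction from alkylation. Li/NH3 reduction followed by Me3SiCl/Et3N traps the regiospecific enolate as the bis(trimethylsilyl) compound F5 (C3 silyl enol ether, C14 silyl ether). MeLi in THF regenerates the lithium enolate free of ammonia, MeI/DMPU methylates C4 from the same face, and Bu4NF in the work-up removes the C14 silyl ether to give 23.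

**Further compounds**
F1 | step 4 | (5aS,9aS)-3-bromo-2,2,5a-trimethyloctahydro-1-benzoxepin-6(2H)-one (C3 epimers) | O=C1CCC[C@@H]2OC(C)(C)C(Br)CC[C@@]21C
F2 | step 13 | enone triflate: 14 with the C3 dithiolane hydrolysed to the ketone | CC1=C(OS(=O)(=O)C(F)(F)F)[C@]2(C)CCC(=O)C=C2CC1
F3 | step 13 | α-bromoenone triflate: F2 with bromine on C4 | CC1=C(OS(=O)(=O)C(F)(F)F)[C@]2(C)CCC(=O)C(Br)=C2CC1
F4 | step 13 | coupled enone triflate: F3 with bromine replaced by the CH2CH2 linker to C14 of the benzoxepinol | CC1=C(OS(=O)(=O)C(F)(F)F)[C@]2(C)CCC(=O)C(CC[C@@]3(O)C(C)=CC[C@@H]4OC(C)(C)CCC[C@@]43C)=C2CC1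
F5 | step 15 | bis(trimethylsilyl) compound: C3 silyl enol ether of the trans-fused reduction product, C14 trimethylsilyl ether | CC1=C(Cc2cc(OC)ccc2OC)[C@]2(C)CCC(O[Si](C)(C)C)=C(CC[C@@]3(O[Si](C)(C)C)C(C)=CC[C@@H]4OC(C)(C)CCC[C@@]43C)[C@H]2CC1
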